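**Plan**
Cuts: first the three MOM acetals. Then, in one retrosynthetic move, the benzylic CH2–aryl bond and the lactone bond O1–C5, which leaves aryl iodide 11 and the acyclic (Z)-dienoic acid 7.
Enabling feature: C5 of the furan-2(5H)-one ring carries the lactone oxygen O1, is allylic to the enol double bond C3=C4, and is flanked by the benzylic CH2. Both bonds are therefore the outcome of a 1,2-oxyarylation of a vinyl group through an η3-allyl spanning C5–C4–C3.
Forward, acid half: 4-hydroxyphenylpyruvic acid and chloroacetaldehyde close a racemic 5-(chloromethyl) lactone, a temporary ring that fixes the alkene geometry. Zinc opens it to 7 (CO2H cis to vinyl) and erases the racemic centre.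
Forward, aryl half: 4-iodophenol is ortho-C-prenylated and protected to 11. The arylative lactonisation then joins 7 and 11 and re-closes the only heterocycle.
Stereochemistry: the single centre C5 (R) is set in that step by the chiral P,N ligand on palladium. Only an acidic deprotection follows, and it leaves C5–H untouched.

Key step: step 6

Assumption: the sense of induction of t-BuPHOX on this substrate class cannot be read from precedent. The ligand enantiomer that gives the (R)-lactone is meant, and a test run settles the choice.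

Step 1
Reactants: 1 4-hydroxyphenylpyruvic acid; 2 chloroacetaldehyde
Product: 4 rac-5-(chloromethyl)-3-hydroxy-4-(4-hydroxyphenyl)furan-2(5H)-one, via aldol adduct 3 (not isolated)
Conditions: K2CO3 (1.2 equiv), 2 (1.5 equiv, 50 wt % in H2O), MeOH–H2O, 0 °C to rt, N2; then 2 M HCl to pH 1, rt
Reagents that add atoms: none
Why: Crossed aldol addition of the easily enolised benzylic carbon of the arylpyruvate to the very electrophilic aldehyde, followed on acidification by lactonisation of the γ-hydroxy-α-keto acid and enolisation (isotetronic acid synthesis), should give 4, whose C5 is racemic on purpose because step 3 erases it.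

Step 2
Reactants: 4 rac-5-(chloromethyl)-3-hydroxy-4-(4-hydroxyphenyl)furan-2(5H)-one
Product: 5 rac-5-(chloromethyl)-3-(methoxymethoxy)-4-[4-(methoxymethoxy)phenyl]furan-2(5H)-one
Conditions: MOMCl (2.6 equiv), iPr2NEt (3 equiv), CH2Cl2, 0 °C
Reagents that add atoms: chloromethyl methyl ether, COCCl
Why: O-Alkylation (Williamson type) of the acidic enol and phenol hydroxyl groups uses an amine too weak to trigger vinylogous E1cB loss of HCl at 0 °C, and the acetals withstand zinc, Ag2CO3 and palladium.

Step 3
Reactants: 5 rac-5-(chloromethyl)-3-(methoxymethoxy)-4-[4-(methoxymethoxy)phenyl]furan-2(5H)-one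
Product: 7 (2Z)-2-(methoxymethoxy)-3-[4-(methoxymethoxy)phenyl]penta-2,4-dienoic acid, via iodomethyl lactone 6 (not isolated)
Conditions: NaI (3 equiv), DME, 85 °C; then acid-washed Zn dust (5 equiv), DME–H2O 9:1, 40 °C, ultrasound; work-up at pH 4; 7 is used at once
Reagents that add atoms: sodium iodide, [Na+].[I-] (its iodine stands in 6 only)
Why: Finkelstein exchange and then zinc-mediated reductive β-elimination of the carboxylate (Boord type, as in the Vasella fragmentation) open the ring, and because the tetrasubstituted alkene was part of that ring, CO2H and the new vinyl group can only emerge cis, i.e. as the (Z)-acid.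

Step 4
Reactants: 8 4-iodophenol; 9 1-bromo-3-methylbut-2-ene (prenyl bromide)
Product: 10 4-iodo-2-(3-methylbut-2-en-1-yl)phenol
Conditions: NaH (1.05 equiv), toluene, 0 °C; then 9 (1.0 equiv), rt
Reagents that add atoms: none
Why: ortho-C-Alkylation of a tight sodium phenoxide ion pair in a non-polar solvent, with the para position blocked by iodine, should place the prenyl group next to the hydroxyl group by SN2 attack at the primary carbon of 9.

Step 5
Reactants: 10 4-iodo-2-(3-methylbut-2-en-1-yl)phenol
Product: 11 4-iodo-1-(methoxymethoxy)-2-(3-methylbut-2-en-1-yl)benzene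
Conditions: MOMCl (1.3 equiv), iPr2NEt (1.6 equiv), CH2Cl2, 0 °C to rt
Reagents that add atoms: chloromethyl methyl ether, COCCl
Why: Standard MOM protection of a phenol (Williamson type) keeps the phenoxide from binding palladium or silver in step 6.

Step 6
Reactants: 7 (2Z)-2-(methoxymethoxy)-3-[4-(methoxymethoxy)phenyl]penta-2,4-dienoic acid; 11 4-iodo-1-(methoxymethoxy)-2-(3-methylbut-2-en-1-yl)benzene
Product: 12 (5R)-3-(methoxymethoxy)-4-[4-(methoxymethoxy)phenyl]-5-{[4-(methoxymethoxy)-3-(3-methylbut-2-en-1-yl)phenyl]methyl}furan-2(5H)-one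
Conditions: Pd2(dba)3 (2.5 mol %), the appropriate enantiomer of t-BuPHOX [4-tert-butyl-2-(2-diphenylphosphinophenyl)-4,5-dihydrooxazole, 6 mol %], Ag2CO3 (0.6 equiv), toluene, 50 °C, dark
Reagents that add atoms: none
Why: Proposed new method: zerovalent palladium inserts into the C–I bond of 11, Ag2CO3 removes iodide and deprotonates 7, the cationic arylpalladium binds the terminal vinyl group, and syn migratory insertion puts the aryl group on the =CH2 carbon (the new CH2–aryl bond) and palladium on the neighbouring CH, which relaxes to an η3-allyl over the later C5–C4–C3; the carboxylate, held cis by the (Z)-alkene, then attacks the CH terminus, giving the lactone and returning zerovalent palladium. The closest known reaction types are the enantioselective Heck insertion/Tsuji–Trost cascades of aryl halides with 1,3-dienes and O-nucleophiles, and the coupling–cyclisation of 2,3-allenoic acids with aryl iodides, which runs through the same kind of 1-carboxy-2-aryl-η3-allylpalladium and closes it to 4-arylfuran-2(5H)-ones with a configurationally stable C5; what is new is the entry into this allyl from a 2,4-dienoic acid and its control by a ligand. The lactone ring closes in a 5-exo-tet mode (oxygen displaces palladium at C5 of the η1 form, i.e. attack at the less substituted allyl terminus), whereas closure at the other terminus would need a three-membered ring and is excluded. C5 is controlled by the ligand alone: either the face of the vinyl group is chosen in the insertion, or, if the allyl faces exchange through an O-bound palladium dienolate, the faster C–O closure of one diastereomeric allyl complex decides (Curtin–Hammett), at the terminus trans to phosphorus. The step needs chemoselectivity for the monosubstituted vinyl group over the trisubstituted prenyl alkene and the tetrasubstituted enol-ether alkene (secured by sterics and allyl stabilisation), aryl transfer to the terminal carbon (secured by allyl formation), and capture faster than β-hydride elimination to the Heck triene (secured by η3 binding, the chelating ligand and the intramolecular carboxylate, which leave divalent palladium no free site).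

Step 7
Reactants: 12 (5R)-tris-MOM lactone
Product: 13 (5R)-3-hydroxy-4-(4-hydroxyphenyl)-5-{[4-hydroxy-3-(3-methylbut-2-en-1-yl)phenyl]methyl}furan-2(5H)-one (target)
Conditions: 3 M aq HCl–MeOH (1:6), 45 °C
Reagents that add atoms: none
Why: Acid-catalysed transacetalisation of the three MOM acetals to dimethoxymethane is a precedented way to free ortho-prenylphenols without chroman closure when the acid is dilute and the temperature moderate, and C5–H is not exchanged under acid, so the (R) configuration should hold.

**Compound list**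
1 | 3-(4-hydroxyphenyl)-2-oxopropanoic acid (4-hydroxyphenylpyruvic acid) | O=C(O)C(=O)Cc1ccc(O)cc1 | starting material
2 | chloroacetaldehyde (about 50 wt % in water) | O=CCCl | starting material
3 | 5-chloro-4-hydroxy-3-(4-hydroxyphenyl)-2-oxopentanoic acid (aldol adduct, racemic diastereomer mixture, present as potassium salt) | O=C(O)C(=O)C(c1ccc(O)cc1)C(O)CCl | intermediate
4 | rac-5-(chloromethyl)-3-hydroxy-4-(4-hydroxyphenyl)furan-2(5H)-one | O=C1OC(CCl)C(c2ccc(O)cc2)=C1O | intermediate
5 | rac-5-(chloromethyl)-3-(methoxymethoxy)-4-[4-(methoxymethoxy)phenyl]furan-2(5H)-one | COCOC1=C(c2ccc(OCOC)cc2)C(CCl)OC1=O | intermediate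
6 | rac-5-(iodomethyl)-3-(methoxymethoxy)-4-[4-(methoxymethoxy)phenyl]furan-2(5H)-one | COCOC1=C(c2ccc(OCOC)cc2)C(CI)OC1=O | intermediate
7 | (2Z)-2-(methoxymethoxy)-3-[4-(methoxymethoxy)phenyl]penta-2,4-dienoic acid | C=C/C(c1ccc(OCOC)cc1)=C(/OCOC)C(=O)O | intermediate
8 | 4-iodophenol | Oc1ccc(I)cc1 | starting material
9 | 1-bromo-3-methylbut-2-ene | CC(C)=CCBr | starting material
10 | 4-iodo-2-(3-methylbut-2-en-1-yl)phenol | CC(C)=CCc1cc(I)ccc1O | intermediate
11 | 4-iodo-1-(methoxymethoxy)-2-(3-methylbut-2-en-1-yl)benzene | CC(C)=CCc1cc(I)ccc1OCOC | intermediate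
12 | (5R)-3-(methoxymethoxy)-4-[4-(methoxymethoxy)phenyl]-5-{[4-(methoxymethoxy)-3-(3-methylbut-2-en-1-yl)phenyl]methyl}furan-2(5H)-one | CC(C)=CCc1cc(C[C@H]2OC(=O)C(OCOC)=C2c2ccc(OCOC)cc2)ccc1OCOC | intermediate
13 | (5R)-3-hydroxy-4-(4-hydroxyphenyl)-5-{[4-hydroxy-3-(3-methylbut-2-en-1-yl)phenyl]methyl}furan-2(5H)-one | CC(C)=CCc1cc(C[C@H]2OC(=O)C(O)=C2c2ccc(O)cc2)ccc1O | target

Total step count: 7. Longest linear sequence: 5 steps (1, 2, 3, 6, 7).

**Steps most likely to fail**

Risk 1 (step 6): β-hydride elimination may outrun C–O closure, or the ligand may discriminate the faces only weakly.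
- The fallback uses known chemistry, sets out from 11 and comes back at 12. It makes the same CH2–aryl bond by epoxide opening and takes C5 from the chiral pool.
- Iodine–magnesium exchange on 11 (iPrMgCl·LiCl, THF, −20 °C), then CuBr·SMe2-catalysed opening of commercial methyl (2R)-oxirane-2-carboxylate at its CH2 terminus, should give methyl (2R)-2-hydroxy-3-[4-(methoxymethoxy)-3-(3-methylbut-2-en-1-yl)phenyl]propanoate F1.
- Esterification with 2-(methoxymethoxy)acetic acid (DCC, DMAP, CH2Cl2) gives methyl (2R)-2-{[(methoxymethoxy)acetyl]oxy}-3-[4-(methoxymethoxy)-3-(3-methylbut-2-en-1-yl)phenyl]propanoate F2.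
- Dieckmann cyclisation (LiN(SiMe3)2, THF, −78 °C) gives (5R)-4-hydroxy-3-(methoxymethoxy)-5-{[4-(methoxymethoxy)-3-(3-methylbut-2-en-1-yl)phenyl]methyl}furan-2(5H)-one F3.
- Tf2O and iPr2NEt at −78 °C give (2R)-4-(methoxymethoxy)-2-{[4-(methoxymethoxy)-3-(3-methylbut-2-en-1-yl)phenyl]methyl}-5-oxo-2,5-dihydrofuran-3-yl trifluoromethanesulfonate F4.
- Suzuki–Miyaura coupling with 4-(methoxymethoxy)phenylboronic acid (Pd(PPh3)4, K3PO4, dioxane, 50 °C) returns to 12.

Risk 2 (step 1): chloride may be displaced at the aldol stage, by oxirane closure through the aldolate or by Feist–Benary-type furan formation through the enolate oxygen, before the lactone closes.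
- The fallback installs the leaving group only after ring closure. It sets out from 1 and comes back at 6, which is then treated with zinc as in the second half of step 3.
- Aldol–lactonisation of 1 with commercial (tert-butyldimethylsilyloxy)acetaldehyde (DBU, DMF, 0 °C; work-up at pH 3) should give rac-5-{[(tert-butyldimethylsilyl)oxy]methyl}-3-hydroxy-4-(4-hydroxyphenyl)furan-2(5H)-one F5.
- MOMCl and iPr2NEt give rac-5-{[(tert-butyldimethylsilyl)oxy]methyl}-3-(methoxymethoxy)-4-[4-(methoxymethoxy)phenyl]furan-2(5H)-one F6.
- Bu4NF buffered with AcOH gives rac-5-(hydroxymethyl)-3-(methoxymethoxy)-4-[4-(methoxymethoxy)phenyl]furan-2(5H)-one F7.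
- Appel iodination (I2, PPh3, imidazole, CH2Cl2) gives 6.

Risk 3 (step 4): O-alkylation and double alkylation may compete with ortho-C-alkylation.
- The fallback delivers the prenyl group by a sigmatropic shift. It sets out from 8 and comes back at 10.
- O-Alkylation of 8 with 3-chloro-3-methylbut-1-yne (DBU, CuCl2 cat., MeCN, 0 °C) should give 1-iodo-4-[(2-methylbut-3-yn-2-yl)oxy]benzene F8.
- Semihydrogenation (H2, Pd/CaCO3 poisoned with Pb(OAc)2, quinoline, EtOAc) gives 1-iodo-4-[(2-methylbut-3-en-2-yl)oxy]benzene F9.
- Aromatic Claisen rearrangement (N,N-diethylaniline, 130 °C) moves the inverted allyl unit to the ortho carbon and gives 10.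

**Further compounds**
F1 | step 6 | methyl (2R)-2-hydroxy-3-[4-(methoxymethoxy)-3-(3-methylbut-2-en-1-yl)phenyl]propanoate | COC(=O)[C@H](O)Cc1ccc(OCOC)c(CC=C(C)C)c1
F2 | step 6 | methyl (2R)-2-{[(methoxymethoxy)acetyl]oxy}-3-[4-(methoxymethoxy)-3-(3-methylbut-2-en-1-yl)phenyl]propanoate | COC(=O)[C@H](OC(=O)COCOC)Cc1ccc(OCOC)c(CC=C(C)C)c1
F3 | step 6 | (5R)-4-hydroxy-3-(methoxymethoxy)-5-{[4-(methoxymethoxy)-3-(3-methylbut-2-en-1-yl)phenyl]methyl}furan-2(5H)-one | CC(C)=CCc1cc(C[C@H]2OC(=O)C(OCOC)=C2O)ccc1OCOC
F4 | step 6 | (2R)-4-(methoxymethoxy)-2-{[4-(methoxymethoxy)-3-(3-methylbut-2-en-1-yl)phenyl]methyl}-5-oxo-2,5-dihydrofuran-3-yl trifluoromethanesulfonate | CC(C)=CCc1cc(C[C@H]2OC(=O)C(OCOC)=C2OS(=O)(=O)C(F)(F)F)ccc1OCOC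
F5 | step 1 | rac-5-{[(tert-butyldimethylsilyl)oxy]methyl}-3-hydroxy-4-(4-hydroxyphenyl)furan-2(5H)-one | CC(C)(C)[Si](C)(C)OCC1OC(=O)C(O)=C1c1ccc(O)cc1
F6 | step 1 | rac-5-{[(tert-butyldimethylsilyl)oxy]methyl}-3-(methoxymethoxy)-4-[4-(methoxymethoxy)phenyl]furan-2(5H)-one | CC(C)(C)[Si](C)(C)OCC1OC(=O)C(OCOC)=C1c1ccc(OCOC)cc1
F7 | step 1 | rac-5-(hydroxymethyl)-3-(methoxymethoxy)-4-[4-(methoxymethoxy)phenyl]furan-2(5H)-one | OCC1OC(=O)C(OCOC)=C1c1ccc(OCOC)cc1
F8 | step 4 | 1-iodo-4-[(2-methylbut-3-yn-2-yl)oxy]benzene | C#CC(C)(C)Oc1ccc(I)cc1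
F9 | step 4 | 1-iodo-4-[(2-methylbut-3-en-2-yl)oxy]benzene | C=CC(C)(C)Oc1ccc(I)cc1
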